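The two bonds to the ketone carbon are cut together: the one from pyridine C3 and the one to C2 of the decanoyl chain. That carbonyl carbon lies between an sp2 carbon of the pyridine ring (C3, meta to N) and the CH2 end of a linear nonyl group. It can therefore enter as carbon monoxide, trapped between a 3-pyridyl–palladium species and a primary alkylborane in one palladium-catalysed carbonylative cross-coupling that forms both C–C bonds. The precursor is 3-bromo-5-decylpyridine, whose C5 decyl chain is installed first by a halogen-selective B-alkyl coupling on 3-bromo-5-iodopyridine. Its partner is B-nonyl-9-BBN, made in situ from 1-nonene.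

Key step: step 2

Remark: the target has no stereocentre and no stereogenic double bond, so it is achiral; no stereocontrol is needed and the route gives the compound as drawn.
Remark: 9-BBN (2) is written as the monomer and used as its commercial 0.5 M solution in THF. 3-Bromo-5-iodopyridine is chosen so that the first alkylation is directed by the C–I/C–Br reactivity gap and not by statistics.

Step 1
Reactants: 1 1-decene; 2 9-borabicyclo[3.3.1]nonane (9-BBN); 3 3-bromo-5-iodopyridine
Product: 5 3-bromo-5-decylpyridine, via B-decyl-9-BBN 4 (not isolated)
Conditions: 1 (1.05 equiv), 9-BBN (1.0 equiv), THF, 0 °C → rt; then 3 (1.0 equiv), PdCl2(dppf)·CH2Cl2 (3 mol%), aq. K3PO4 (3 equiv), DMF/THF, rt; aqueous work-up, silica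
Reagents that add atoms: none
Why: Anti-Markovnikov hydroboration of the terminal alkene should put boron on the terminal carbon, and the B-alkyl Suzuki–Miyaura coupling should then take place at the C–I bond of 3, which undergoes oxidative addition far faster than C–Br at room temperature, so the bromide is kept for step 2 and no stereocentre is formed.

Step 2
Reactants: 5 3-bromo-5-decylpyridine; 6 1-nonene; 2 9-BBN; 7 carbon monoxide
Product: 9 1-(5-decylpyridin-3-yl)decan-1-one, via B-nonyl-9-BBN 8 (not isolated)
Conditions: 6 (1.6 equiv), 9-BBN (1.5 equiv), THF, 0 °C → rt; then 5, Pd(OAc)2 (3 mol%), Xantphos (4 mol%), finely ground K3PO4 (3 equiv), CO (5 bar), toluene/THF, 70 °C; aqueous work-up, silica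
Reagents that add atoms: none
Why: Pd(0) should insert into the C3–Br bond of 5, CO should coordinate and undergo migratory insertion to give a (5-decylnicotinoyl)palladium(II) bromide, the primary nonyl group should then transfer from the phosphate-activated borane 8, and acyl–alkyl reductive elimination should release ketone 9 and return Pd(0). The closest known reaction type is the palladium-catalysed carbonylative Suzuki–Miyaura coupling of B-alkyl-9-BBN reagents with aryl halides, supported by Pd/Xantphos carbonylations of aryl and 3-pyridyl bromides. No ring is closed and no stereocentre is created, so neither a closure mode nor a controlling element arises. The step needs chemoselectivity for CO insertion ahead of transmetalation, since otherwise the alkyl group couples directly to C3 without the carbonyl; this is addressed by CO pressure, by a wide-bite-angle ligand that stabilises the acyl complex and favours acyl–alkyl reductive elimination over β-hydride elimination, and by a sparingly soluble base that keeps the borate concentration low. In the substrate, the single C–Br bond at C3 is the only site for oxidative addition and is remote from the ring nitrogen, so chelation does not interfere, and the unbranched primary B–C bond of 8 should transfer in preference to the two secondary cage B–C bonds. A small excess of alkene over 9-BBN leaves no B–H to reduce the ketone formed.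

Compound list
1 | 1-decene | C=CCCCCCCCC | starting material
2 | 9-borabicyclo[3.3.1]nonane (9-BBN) | C1CC2CCCC(C1)B2 | starting material
3 | 3-bromo-5-iodopyridine | Brc1cncc(I)c1 | starting material
4 | B-decyl-9-BBN (9-decyl-9-borabicyclo[3.3.1]nonane) | CCCCCCCCCCB1C2CCCC1CCC2 | intermediate
5 | 3-bromo-5-decylpyridine | CCCCCCCCCCc1cncc(Br)c1 | intermediate
6 | 1-nonene | C=CCCCCCCC | starting material
7 | carbon monoxide | [C-]#[O+] | starting material
8 | B-nonyl-9-BBN (9-nonyl-9-borabicyclo[3.3.1]nonane) | CCCCCCCCCB1C2CCCC1CCC2 | intermediate
9 | 1-(5-decylpyridin-3-yl)decan-1-one | CCCCCCCCCCc1cncc(C(=O)CCCCCCCCC)c1 | target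

Total step count: 2
Longest linear sequence: 2 steps (3 → 5 → 9)

Steps most likely to fail (the route has only two steps, so both are ranked and there is no third):

1. Step 2 (key step). The alkyl group may transmetalate to the aryl–palladium intermediate before CO has inserted, giving coupling without the carbonyl. Oxidative addition of the C–Br bond may also be slowed by CO, or the acyl(alkyl)palladium species may undergo β-hydride elimination. Fallback: setting out from 5, the two bonds to the carbonyl carbon are made in separate operations. Aminocarbonylation of 5 with N,O-dimethylhydroxylamine hydrochloride (Pd(OAc)2, Xantphos, K3PO4, CO 1 atm, toluene, 90 °C) should give the Weinreb amide 5-decyl-N-methoxy-N-methylpyridine-3-carboxamide F1, a transformation well established for 3-pyridyl bromides and free of any competing alkyl transfer. Addition of commercial nonylmagnesium bromide (THF, 0 °C) then stops at the chelated tetrahedral intermediate and, after aqueous NH4Cl, returns to the route at 9.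

2. Step 1. Halogen discrimination may be lost, with coupling also at C–Br and double alkylation, or transmetalation may stall because the pyridine nitrogen binds the borane. Fallback: setting out from 3, the chain is attached as an alkyne instead of an alkylborane. Sonogashira coupling with 1-decyne (PdCl2(PPh3)2, CuI, Et3N, THF, rt) should be selective for the C–I bond and give 3-bromo-5-(dec-1-yn-1-yl)pyridine F2. The triple bond is then saturated with diimide generated from excess p-toluenesulfonyl hydrazide and NaOAc (DME/H2O, reflux), which leaves the aryl C–Br bond intact, and the sequence returns to the route at 5.

Further compounds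
F1 | step 2 | 5-decyl-N-methoxy-N-methylpyridine-3-carboxamide | CCCCCCCCCCc1cncc(C(=O)N(C)OC)c1
F2 | step 1 | 3-bromo-5-(dec-1-yn-1-yl)pyridine | CCCCCCCCC#Cc1cncc(Br)c1
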